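**Retrosynthetic overview**
1. Feature: ring A (C4a, C5, C6, C7, C8, C8a) carries H on C5, OMe on C6, OH on C7 and OMe on C8. This is the substituent array of a 2-alkyl-3,5-dimethoxy-4-pyranone read from its C6 to its C2, with the ring oxygen exchanged for the carbon C4a.
2. Key disconnection: C4a–C8a and C4a–C5 of tetralone 18 lead back to pyranone methyl ketone 15. The ketone methyl carbon becomes C4a; ring B closes first and carbocyclic ring A second, in one operation.
3. After the key step: the C4 ketone is turned into C3–CHO and C3=C4 (chloroformylation, hydrodechlorination), then both benzyl ethers are removed.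
4. Before the key step: 15 comes from Wacker oxidation of allyl pyranone 14, whose pyranone ring is assembled from aldehyde 9 and enaminone 11 (aldol, oxidation, acid cyclisation).
5. Aldehyde 9 comes from an organocatalytic Michael addition of pent-4-enal to nitrostyrene 4 (sets C2), then reduction, benzylation and Nef reaction. C1 stays labile until step 10 fixes it.

Key step: step 10

Remark 1: atom labels C1–C8a are those of the target drawn as a 1-aryl-1,2-dihydronaphthalene-3-carbaldehyde (C1 aryl-bearing, C2 hydroxymethyl-bearing, C3 formyl-bearing, C4 =CH). Names of 18–21 use these locants; Ar = 4-(benzyloxy)-3,5-dimethoxyphenyl.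
Remark 2: C1 is epimerisable from aldehyde 9 onward, and the syn Michael adduct carries the C1 configuration opposite to the one needed. C1 is therefore not controlled before step 10; 12–15 are carried as C1 epimer pairs and their SMILES leave C1 open.

**Route**

Step 1
Reactants: 1 syringaldehyde (4-hydroxy-3,5-dimethoxybenzaldehyde)
Product: 2 4-(benzyloxy)-3,5-dimethoxybenzaldehyde
Conditions: BnBr, K2CO3, DMF, 60 °C
Reagents that add atoms: benzyl bromide, BrCc1ccccc1
Why: Williamson etherification of the acidic phenol gives a benzyl ether that should last until the final step.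

Step 2
Reactants: 2 4-(benzyloxy)-3,5-dimethoxybenzaldehyde; 3 nitromethane
Product: 4 2-(benzyloxy)-1,3-dimethoxy-5-[(E)-2-nitroethenyl]benzene
Conditions: NH4OAc, AcOH, 100 °C
Reagents that add atoms: none
Why: Henry condensation with dehydration in the same pot should give the conjugated (E)-nitroalkene as the thermodynamic isomer.

Step 3
Reactants: 4 nitrostyrene; 5 pent-4-enal (3 equiv)
Product: 7 (2S)-2-[(1R)-1-Ar-2-nitroethyl]pent-4-en-1-ol, via nitro aldehyde 6 (not isolated)
Conditions: (R)-2-[diphenyl(trimethylsilyloxy)methyl]pyrrolidine (10 mol%), PhCO2H (10 mol%), toluene, 0 °C to rt; then NaBH4, MeOH, 0 °C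
Reagents that add atoms: none
Why: Hayashi–Jørgensen enamine Michael addition, in which the E-enamine of 5 attacks the nitroalkene with the face turned away from the diphenyl(silyloxy)methyl group through a synclinal open transition state, so that the catalyst sets C2 as S (syn adduct, C1 R); immediate borohydride reduction removes the epimerisable aldehyde.

Step 4
Reactants: 7 nitro alcohol
Product: 8 2-(benzyloxy)-5-[(2R,3S)-3-(benzyloxymethyl)-1-nitrohex-5-en-2-yl]-1,3-dimethoxybenzene
Conditions: BnOC(=NH)CCl3 (1.5 equiv), TfOH (5 mol%), CH2Cl2–cyclohexane, 0 °C to rt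
Reagents that add atoms: benzyl 2,2,2-trichloroacetimidate, N=C(OCc1ccccc1)C(Cl)(Cl)Cl
Why: acid-catalysed imidate benzylation of the primary alcohol is chosen because basic benzylation would form and O-alkylate the nitronate.

Step 5
Reactants: 8 nitro benzyl ether
Product: 9 (2R,3S)-2-Ar-3-(benzyloxymethyl)hex-5-enal
Conditions: NaOMe, MeOH, 0 °C; then aq. TiCl3, NH4OAc, THF, pH 5–6, rt
Reagents that add atoms: water, O
Why: Nef reaction in the McMurry variant, in which trivalent titanium reduces the nitronate to the imine that hydrolyses to the aldehyde under buffered conditions sparing the alkene and the benzyl ethers; C2 is not touched.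

Step 6
Reactants: 10 1,3-dimethoxypropan-2-one
Product: 11 (Z)-4-(dimethylamino)-1,3-dimethoxybut-3-en-2-one
Conditions: Me2NCH(OMe)2 (1.05 equiv), toluene, 90 °C
Reagents that add atoms: N,N-dimethylformamide dimethyl acetal, COC(OC)N(C)C
Why: aminomethylenation of one activated α-methylene gives the enaminone, and the vinylogous amide formed deactivates the second methylene so that mono-condensation is expected.

Step 7
Reactants: 9 aldehyde; 11 enaminone (1.5 equiv)
Product: 12 (1Z,7S)-6-Ar-7-(benzyloxymethyl)-1-(dimethylamino)-5-hydroxy-2,4-dimethoxydeca-1,9-dien-3-one (diastereomer mixture at C4–C6)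
Conditions: 11, LiN(SiMe3)2, THF, −78 °C; then 9, −78 °C; AcOH quench
Reagents that add atoms: none
Why: directed aldol addition, in which 11 is deprotonated at its only enolisable carbon (CH2OMe) and the lithium enolate should add to the aldehyde at −78 °C faster than it deprotonates it; the new carbinol and C–OMe centres become sp2 later and C1 is reset in step 10.

Step 8
Reactants: 12 aldol adduct
Product: 14 2-[(2S)-1-Ar-2-(benzyloxymethyl)pent-4-en-1-yl]-3,5-dimethoxy-4H-pyran-4-one (both C1 epimers), via diketo enaminone 13 (not isolated)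
Conditions: Dess–Martin periodinane, CH2Cl2, 0 °C to rt; then CF3CO2H, CH2Cl2, rt
Reagents that add atoms: none
Why: Dess–Martin oxidation gives the 1,3-diketone, whose enol oxygen adds to the enaminone carbon under acid with loss of dimethylamine (cyclocondensation to the 4-pyranone); equilibration of C1 at this stage is accepted.

Step 9
Reactants: 14 allyl pyranone
Product: 15 2-[(2S)-1-Ar-2-(benzyloxymethyl)-4-oxopentyl]-3,5-dimethoxy-4H-pyran-4-one (both C1 epimers)
Conditions: PdCl2 (10 mol%), CuCl (1 equiv), O2 (1 atm), DMF–H2O 7:1, rt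
Reagents that add atoms: water, O
Why: Tsuji–Wacker oxidation, in which Markovnikov hydroxypalladation of the monosubstituted alkene should give the methyl ketone while pyranone and benzyl ethers stay inert.

Step 10
Reactants: 15 pyranone methyl ketone
Product: 18 (1S,2S)-1-Ar-2-(benzyloxymethyl)-7-hydroxy-6,8-dimethoxy-2,3-dihydronaphthalen-4(1H)-one, via spiro adduct 16 (not isolated), via ring-opened formyl enedione 17 (not isolated)
Conditions: KOt-Bu (3 equiv), t-BuOH–THF 1:1 (0.01 M, degassed), 0 °C to rt; then AcOH
Reagents that add atoms: none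
Why: Proposed new method: the methyl-side enolate carbon (C4a) of the ketone should add in conjugate fashion to the pyranone carbon C8a to give spiro adduct 16 (ring B, 6-(enolendo)-exo-trig, chair-like); E1cB expulsion of the ring oxygen then opens the heterocycle to formyl enedione 17, and C4a, now doubly activated, condenses with the formyl carbon C5 (ring A, 6-(enolexo)-exo-trig aldol) with loss of water and enolisation of the former pyranone carbonyl to the C7 phenol. The closest known reactions are the base-induced ring transformations of pyrylium salts and 4-pyranones by CH-acids, in which one carbon takes the place of the ring oxygen, and the aldol aromatisation of pyranone-masked 1,3,5-tricarbonyl chains; the intramolecular case with a plain methyl ketone is new. Regiochemistry rests on the tether: only the methyl carbon reaches C8a through a six-membered transition state, whereas the internal carbon C3 would close a four-membered ring at C8a or a bridged ring with a bridgehead double bond at C5 or C7. C2 is carried over from 15; C1, acidic beside the pyranone, should epimerise under the alkoxide faster than ring B closes, and the chair transition state with aryl and benzyloxymethyl both equatorial and the ring oxygen (not the C8 methoxy flank) next to the aryl group is expected to channel both epimers into the trans tetralone, in which C1 is no longer labile. The irreversible aromatisation drives the sequence, and low temperature with a short reaction time is chosen so that the internal enolate does not expel the C1 carbanion (retro-Michael), which would erode C2.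

Step 11
Reactants: 18 tetralone
Product: 19 (1S,2R)-1-Ar-2-(benzyloxymethyl)-4-chloro-7-hydroxy-6,8-dimethoxy-1,2-dihydronaphthalene-3-carbaldehyde
Conditions: POCl3 (3 equiv), DMF (6 equiv), CH2Cl2, 0 to 40 °C; then aq. NaOAc, rt
Reagents that add atoms: N,N-dimethylformamide, CN(C)C=O; phosphoryl chloride, O=P(Cl)(Cl)Cl; water, O
Why: Vilsmeier–Haack–Arnold chloroformylation, in which the chloroiminium ion formylates the ketone enol at C3 and exchanges the C4 oxygen for chloride, and the acetate work-up hydrolyses the iminium salt and any formate formed at the hindered C7 phenol; the temperature is kept at or below 40 °C to spare the two electron-rich rings.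

Step 12
Reactants: 19 chloro enal
Product: 20 (1S,2R)-1-Ar-2-(benzyloxymethyl)-7-hydroxy-6,8-dimethoxy-1,2-dihydronaphthalene-3-carbaldehyde
Conditions: Pd(PPh3)4 (5 mol%), HCO2H (2 equiv), Et3N (3 equiv), DMF, 60 °C
Reagents that add atoms: none
Why: palladium-catalysed formate hydrogenolysis of a vinylogous acid chloride, in which zerovalent palladium inserts into the activated C4–Cl bond and formate exchange, loss of CO2 and reductive elimination give C4–H without touching the enal, the benzyl ethers or the stereocentres.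

Step 13
Reactants: 20 bis-benzyl enal
Product: 21 (1S,2R)-7-hydroxy-1-(4-hydroxy-3,5-dimethoxyphenyl)-2-(hydroxymethyl)-6,8-dimethoxy-1,2-dihydronaphthalene-3-carbaldehyde (target)
Conditions: BCl3 (6 equiv), C6HMe5 (6 equiv), CH2Cl2, −78 to −40 °C; then MeOH
Reagents that add atoms: none
Why: Lewis acid debenzylation with BCl3 and pentamethylbenzene as non-basic benzyl cation scavenger should cleave the aryl and the primary alkyl benzyl ether at low temperature and leave the methyl ethers, the enal and the C3=C4 bond intact, which hydrogenolysis would not.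

**Compound list**
1 | syringaldehyde (4-hydroxy-3,5-dimethoxybenzaldehyde) | COc1cc(C=O)cc(OC)c1O | starting material
2 | 4-(benzyloxy)-3,5-dimethoxybenzaldehyde | COc1cc(C=O)cc(OC)c1OCc1ccccc1 | intermediate
3 | nitromethane | C[N+](=O)[O-] | starting material
4 | 2-(benzyloxy)-1,3-dimethoxy-5-[(E)-2-nitroethenyl]benzene | COc1cc(/C=C/[N+](=O)[O-])cc(OC)c1OCc1ccccc1 | intermediate
5 | pent-4-enal | C=CCCC=O | starting material
6 | (2S)-2-[(1R)-1-(4-benzyloxy-3,5-dimethoxyphenyl)-2-nitroethyl]pent-4-enal | COc1cc([C@H](C[N+](=O)[O-])[C@@H](C=O)CC=C)cc(OC)c1OCc1ccccc1 | intermediate (not isolated)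
7 | (2S)-2-[(1R)-1-(4-benzyloxy-3,5-dimethoxyphenyl)-2-nitroethyl]pent-4-en-1-ol | COc1cc([C@H](C[N+](=O)[O-])[C@@H](CO)CC=C)cc(OC)c1OCc1ccccc1 | intermediate
8 | 2-(benzyloxy)-5-[(2R,3S)-3-(benzyloxymethyl)-1-nitrohex-5-en-2-yl]-1,3-dimethoxybenzene | COc1cc([C@H](C[N+](=O)[O-])[C@@H](COCc2ccccc2)CC=C)cc(OC)c1OCc1ccccc1 | intermediate
9 | (2R,3S)-2-(4-benzyloxy-3,5-dimethoxyphenyl)-3-(benzyloxymethyl)hex-5-enal (C2 of the hexenal = C1 of the target, labile) | COc1cc([C@H](C=O)[C@@H](COCc2ccccc2)CC=C)cc(OC)c1OCc1ccccc1 | intermediate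
10 | 1,3-dimethoxypropan-2-one | COCC(=O)COC | starting material
11 | (Z)-4-(dimethylamino)-1,3-dimethoxybut-3-en-2-one | COCC(=O)/C(OC)=C/N(C)C | intermediate
12 | (1Z,7S)-6-(4-benzyloxy-3,5-dimethoxyphenyl)-7-(benzyloxymethyl)-1-(dimethylamino)-5-hydroxy-2,4-dimethoxydeca-1,9-dien-3-one; diastereomer mixture at C4, C5, C6 | COc1cc(C(C(O)C(OC)C(=O)/C(OC)=C/N(C)C)[C@@H](COCc2ccccc2)CC=C)cc(OC)c1OCc1ccccc1 | intermediate
13 | (1Z,7S)-6-(4-benzyloxy-3,5-dimethoxyphenyl)-7-(benzyloxymethyl)-1-(dimethylamino)-2,4-dimethoxydeca-1,9-diene-3,5-dione; both C6 epimers, enolised | COc1cc(C(C(=O)C(OC)C(=O)/C(OC)=C/N(C)C)[C@@H](COCc2ccccc2)CC=C)cc(OC)c1OCc1ccccc1 | intermediate (not isolated)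
14 | 2-[(2S)-1-(4-benzyloxy-3,5-dimethoxyphenyl)-2-(benzyloxymethyl)pent-4-en-1-yl]-3,5-dimethoxy-4H-pyran-4-one; both C1 epimers | COc1cc(C([C@@H](COCc2ccccc2)CC=C)C2=C(OC)C(=O)C(OC)=CO2)cc(OC)c1OCc1ccccc1 | intermediate
15 | 2-[(2S)-1-(4-benzyloxy-3,5-dimethoxyphenyl)-2-(benzyloxymethyl)-4-oxopentyl]-3,5-dimethoxy-4H-pyran-4-one; both C1 epimers, the (1S,2S) epimer is the one that closes to the trans tetralone | COc1cc(C([C@@H](COCc2ccccc2)CC(C)=O)C2=C(OC)C(=O)C(OC)=CO2)cc(OC)c1OCc1ccccc1 | intermediate (key-step precursor)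
16 | 11-(4-benzyloxy-3,5-dimethoxyphenyl)-10-(benzyloxymethyl)-3,5-dimethoxy-1-oxaspiro[5.5]undec-2-ene-4,8-dione, aryl and benzyloxymethyl trans, C2 and C1 of the target as in 18 | O=C1C[C@H](COCc2ccccc2)[C@@H](c2cc(OC)c(OCc3ccccc3)c(OC)c2)C2(C1)OC=C(OC)C(=O)C2OC | intermediate (not isolated)
17 | 4-[2-(4-benzyloxy-3,5-dimethoxyphenyl)-3-(benzyloxymethyl)-5-oxocyclohexylidene]-1-hydroxy-2,4-dimethoxybut-1-en-3-one (enol of the formyl ketone), ring substituents trans as in 18 | O=C1C[C@H](COCc2ccccc2)[C@@H](c2cc(OC)c(OCc3ccccc3)c(OC)c2)C(C1)=C(OC)C(=O)C(OC)=CO | intermediate (not isolated)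
18 | (1S,2S)-1-(4-benzyloxy-3,5-dimethoxyphenyl)-2-(benzyloxymethyl)-7-hydroxy-6,8-dimethoxy-2,3-dihydronaphthalen-4(1H)-one (trans) | COc1cc([C@H]2c3c(cc(OC)c(O)c3OC)C(=O)C[C@@H]2COCc2ccccc2)cc(OC)c1OCc1ccccc1 | intermediate (key-step product)
19 | (1S,2R)-1-(4-benzyloxy-3,5-dimethoxyphenyl)-2-(benzyloxymethyl)-4-chloro-7-hydroxy-6,8-dimethoxy-1,2-dihydronaphthalene-3-carbaldehyde | COc1cc([C@H]2c3c(cc(OC)c(O)c3OC)C(Cl)=C(C=O)[C@@H]2COCc2ccccc2)cc(OC)c1OCc1ccccc1 | intermediate
20 | (1S,2R)-1-(4-benzyloxy-3,5-dimethoxyphenyl)-2-(benzyloxymethyl)-7-hydroxy-6,8-dimethoxy-1,2-dihydronaphthalene-3-carbaldehyde | COc1cc([C@H]2c3c(cc(OC)c(O)c3OC)C=C(C=O)[C@@H]2COCc2ccccc2)cc(OC)c1OCc1ccccc1 | intermediate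
21 | (1S,2R)-7-hydroxy-1-(4-hydroxy-3,5-dimethoxyphenyl)-2-(hydroxymethyl)-6,8-dimethoxy-1,2-dihydronaphthalene-3-carbaldehyde | COc1cc([C@H]2c3c(cc(OC)c(O)c3OC)C=C(C=O)[C@@H]2CO)cc(OC)c1O | target

**Step count**
Total steps: 13. Longest linear sequence: 12 (steps 1–5 and 7–13; step 6 is the side branch).

**Steps most likely to fail**

1. Step 10. Three processes may go wrong:
- The substrate may rest as its unreactive C1 carbanion, so that the hindered, fully substituted C8a is not attacked.
- The two C1 epimers may close at similar rates and give a cis/trans mixture.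
- Retro-Michael fragmentation through the internal enolate may erode the configuration at C2.

Fallback with known chemistry, setting out from 15: aqueous Ba(OH)2 in MeOH at room temperature opens the pyranone by hydroxide addition at C5, the classical alkaline hydrolysis of 4-pyranones to 1,3,5-tricarbonyl compounds. After buffering to pH 6 this gives (7S)-6-(4-benzyloxy-3,5-dimethoxyphenyl)-7-(benzyloxymethyl)-2,4-dimethoxy-3,5,9-trioxodecanal F1 as an enol mixture. Brief treatment of F1 with dilute KOH in MeOH (or a pH 9 carbonate buffer) then lets ordinary ketone aldol chemistry form C4a–C8a (methyl ketone onto the free C8a carbonyl) and C4a–C5 (condensation with the formyl group). Loss of two molecules of water rejoins the route at tetralone 18.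

2. Step 11. The chloroiminium reagent may formylate the electron-rich pendant ring or C5 of ring A, or leave the C7 phenol as a formate or phosphate, instead of reacting cleanly at the ketone.

Fallback, setting out from 18: Bredereck's reagent t-BuOCH(NMe2)2 in toluene at 80 °C gives the enaminone (1S,2R,E)-1-(4-benzyloxy-3,5-dimethoxyphenyl)-2-(benzyloxymethyl)-3-[(dimethylamino)methylidene]-7-hydroxy-6,8-dimethoxy-2,3-dihydronaphthalen-4(1H)-one F2. 1,2-Reduction with LiAlH4 in THF at 0 °C gives the amino allylic alcohol (1S,2R,E)-1-(4-benzyloxy-3,5-dimethoxyphenyl)-2-(benzyloxymethyl)-3-[(dimethylamino)methylidene]-6,8-dimethoxy-1,2,3,4-tetrahydronaphthalene-4,7-diol F3. Dilute aqueous HCl then hydrolyses the enamine and eliminates the benzylic C4 hydroxyl (reductive carbonyl transposition of an enaminone) to give enal 20 directly; the route is rejoined at 20, so 19 and step 12 are bypassed.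

3. Step 7. The lithium enolate may deprotonate the acidic α-aryl aldehyde instead of adding to it, or the aldolate may revert on warming.

Fallback, setting out from 9: Pinnick oxidation (NaClO2, NaH2PO4, 2-methylbut-2-ene, t-BuOH–H2O) gives (2R,3S)-2-(4-benzyloxy-3,5-dimethoxyphenyl)-3-(benzyloxymethyl)hex-5-enoic acid F4. Oxalyl chloride with catalytic DMF gives (2R,3S)-2-(4-benzyloxy-3,5-dimethoxyphenyl)-3-(benzyloxymethyl)hex-5-enoyl chloride F5. F5 C-acylates the lithium enolate of 11 (2.2 equiv, THF, −78 °C, inverse addition) to give diketone 13 directly. The route is rejoined at 13, which is closed to 14 with CF3CO2H as in step 8.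

**Further compounds**
F1 | step 10 | (7S)-6-(4-benzyloxy-3,5-dimethoxyphenyl)-7-(benzyloxymethyl)-2,4-dimethoxy-3,5,9-trioxodecanal (both C6 epimers, enol mixture) | O=CC(OC)C(=O)C(OC)C(=O)C(c1cc(OC)c(OCc2ccccc2)c(OC)c1)[C@@H](COCc1ccccc1)CC(C)=O
F2 | step 11 | (1S,2R,E)-1-(4-benzyloxy-3,5-dimethoxyphenyl)-2-(benzyloxymethyl)-3-[(dimethylamino)methylidene]-7-hydroxy-6,8-dimethoxy-2,3-dihydronaphthalen-4(1H)-one | COc1cc([C@H]2c3c(cc(OC)c(O)c3OC)C(=O)/C(=C/N(C)C)[C@@H]2COCc2ccccc2)cc(OC)c1OCc1ccccc1
F3 | step 11 | (1S,2R,E)-1-(4-benzyloxy-3,5-dimethoxyphenyl)-2-(benzyloxymethyl)-3-[(dimethylamino)methylidene]-6,8-dimethoxy-1,2,3,4-tetrahydronaphthalene-4,7-diol (C4 epimers) | COc1cc([C@H]2c3c(cc(OC)c(O)c3OC)C(O)/C(=C/N(C)C)[C@@H]2COCc2ccccc2)cc(OC)c1OCc1ccccc1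
F4 | step 7 | (2R,3S)-2-(4-benzyloxy-3,5-dimethoxyphenyl)-3-(benzyloxymethyl)hex-5-enoic acid | COc1cc([C@H](C(=O)O)[C@@H](COCc2ccccc2)CC=C)cc(OC)c1OCc1ccccc1
F5 | step 7 | (2R,3S)-2-(4-benzyloxy-3,5-dimethoxyphenyl)-3-(benzyloxymethyl)hex-5-enoyl chloride | COc1cc([C@H](C(=O)Cl)[C@@H](COCc2ccccc2)CC=C)cc(OC)c1OCc1ccccc1
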